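Ring B is read as a Diels–Alder adduct: diene C5=C6–C7=C8, dienophile C9=C10. Because O3 on C3 of ring A stands 1,4 to the C6 carbonyl, O3 is lent to C6 as its enol-ether oxygen, so the precursor is a monocyclic (R)-2,3-dihydrofuran carrying an (E)-propenyl group and a (Z)-enoate arm. One intramolecular [4+2] cycloaddition forges C5–C10 and C8–C9, closes rings A and B, and through the temporary O3–C6 bridge relays C3 to C10 and C9 (O3 and C11 both anti to the C10 methyl). Hydrolysis then releases the C3 hydroxyl and the C6 ketone; C5, α to that ketone, is equilibrated to the trans fusion, and dehydrogenation installs C7=C8.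

Key step: step 8

Remark: drimane numbering is used for all intermediates (ring A = C1–C5 and C10; ring B = C5–C10; C11 = the CH2O carbon on C9; C12 = the methyl on C8; O3 = the oxygen on C3).
Remark: the kinetic resolution in step 2 is assumed to follow the usual sense for terminal epoxides, the (S,S)-catalyst consuming the (R)-epoxide.

Step 1
Reactants: 1 methyl 3,3-dimethylpent-4-enoate
Product: 2 methyl 3-methyl-3-(oxiran-2-yl)butanoate (racemic)
Conditions: mCPBA, NaHCO3, CH2Cl2, 0 → 40 °C
Reagents that add atoms: 3-chloroperoxybenzoic acid (mCPBA), OOC(=O)c1cccc(Cl)c1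
Why: Prilezhaev epoxidation of the only C=C should proceed slowly but cleanly under buffered conditions; the new stereocentre (the future C3) is formed racemic and is resolved in step 2.

Step 2
Reactants: 2 methyl 3-methyl-3-(oxiran-2-yl)butanoate (racemic)
Product: 3 methyl 3-methyl-3-[(2S)-oxiran-2-yl]butanoate
Conditions: (S,S)-(salen)Co(OAc) (0.5 mol %; trivalent cobalt; salen = N,N′-bis(3,5-di-tert-butylsalicylidene)cyclohexane-1,2-diamine), H2O (0.55 equiv), THF, 0 °C → rt; distillation
Reagents that add atoms: none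
Why: Jacobsen hydrolytic kinetic resolution should hydrolyse the (R)-epoxide much faster (terminal tert-alkyl oxiranes are good substrates), so the (S)-epoxide, whose carbinol carbon becomes C3 (R) of the target, is recovered from the diol.

Step 3
Reactants: 3 methyl 3-methyl-3-[(2S)-oxiran-2-yl]butanoate; 4 1-(trimethylsilyl)propyne
Product: 6 (5R)-4,4-dimethyl-5-[4-(trimethylsilyl)but-3-yn-1-yl]oxolan-2-one, via hydroxy ester 5 (not isolated)
Conditions: 4, n-BuLi, THF, −78 → −20 °C; then BF3·OEt2 and 3, −78 °C; NaHCO3 aq.; then TsOH (cat.), CH2Cl2, rt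
Reagents that add atoms: none
Why: BF3-assisted SN2 opening of the epoxide at its CH2 terminus by the propargylic lithium reagent should outrun addition to the β-quaternary ester at −78 °C and leaves the stereocentre untouched; the γ-hydroxy ester then lactonises (gem-dimethyl effect) with loss of methanol.

Step 4
Reactants: 6 (5R)-4,4-dimethyl-5-[4-(trimethylsilyl)but-3-yn-1-yl]oxolan-2-one
Product: 8 (5R)-4,4-dimethyl-5-[4-(trimethylsilyl)but-3-yn-1-yl]-4,5-dihydrofuran-2-yl diphenyl phosphate, via potassium lactone enolate 7 (not isolated)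
Conditions: KHMDS, THF–DMPU, −78 °C; then (PhO)2P(O)Cl, −78 → 0 °C
Reagents that add atoms: diphenyl chlorophosphate, O=P(Cl)(Oc1ccccc1)Oc1ccccc1
Why: Enolisation at the only lactone α-CH2 (C5) and O-phosphorylation should give the cyclic ketene acetal phosphate, fixing the C5=C6 enol-ether double bond inside the ring; the silylalkyne offers no competing acidic site.

Step 5
Reactants: 8 (5R)-4,4-dimethyl-5-[4-(trimethylsilyl)but-3-yn-1-yl]-4,5-dihydrofuran-2-yl diphenyl phosphate; 9 (E)-prop-1-en-1-ylboronic acid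
Product: 10 (2R)-3,3-dimethyl-5-[(1E)-prop-1-en-1-yl]-2-[4-(trimethylsilyl)but-3-yn-1-yl]-2,3-dihydrofuran
Conditions: Pd(PPh3)4 (5 mol %), Na2CO3 (2 M aq.), DME, 70 °C
Reagents that add atoms: none
Why: Suzuki–Miyaura coupling of the ketene acetal phosphate (a vinyl pseudohalide) with the alkenylboronic acid should form C6–C7 with retention of the E geometry, giving the semicyclic 2-alkoxydiene.

Step 6
Reactants: 10 (2R)-3,3-dimethyl-5-[(1E)-prop-1-en-1-yl]-2-[4-(trimethylsilyl)but-3-yn-1-yl]-2,3-dihydrofuran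
Product: 12 methyl 5-[(2R)-3,3-dimethyl-5-[(1E)-prop-1-en-1-yl]-2,3-dihydrofuran-2-yl]pent-2-ynoate, via lithium acetylide 11 (not isolated)
Conditions: MeLi·LiBr, THF, 0 °C → rt; then ClCO2Me, −78 °C; kept cold and used at once
Reagents that add atoms: methyl chloroformate, COC(=O)Cl
Why: MeLi should cleave the alkynyl–silicon bond (silicon-to-lithium exchange) to the acetylide, which is C-acylated by the chloroformate; the enol-ether diene tolerates these basic, non-acidic conditions.

Step 7
Reactants: 12 methyl 5-[(2R)-3,3-dimethyl-5-[(1E)-prop-1-en-1-yl]-2,3-dihydrofuran-2-yl]pent-2-ynoate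
Product: 14 methyl (2Z)-5-[(2R)-3,3-dimethyl-5-[(1E)-prop-1-en-1-yl]-2,3-dihydrofuran-2-yl]-3-methylpent-2-enoate, via alkenylcuprate 13 (not isolated)
Conditions: Me2CuLi (from CuI and MeLi), THF, −78 °C; MeOH, then NH4Cl/NH3 aq., at −78 °C
Reagents that add atoms: lithium dimethylcuprate, [Li+].C[Cu-]C
Why: Syn carbocupration of the ynoate (Gilman cuprate conjugate addition) places the new methyl on C10 cis to copper, and protonation with retention at −78 °C should give the (Z)-enoate in which the chain carbon C1 and the ester carbon C11 are cis.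

Step 8
Reactants: 14 methyl (2Z)-5-[(2R)-3,3-dimethyl-5-[(1E)-prop-1-en-1-yl]-2,3-dihydrofuran-2-yl]-3-methylpent-2-enoate
Product: 15 methyl (3R,5S,8R,9R,10S)-3,6-epoxydrim-6-en-11-oate (cis-fused bridged enol ether; H-5, H-8, H-9 and the C10 methyl on one face, the O3–C6 bridge, C11 and C12 on the other)
Conditions: degassed PhMe (0.01 M), BHT (cat.), silylated sealed tube, 170 °C
Reagents that add atoms: none
Why: This is a thermal normal-electron-demand intramolecular Diels–Alder reaction in which the HOMO of the cyclic 2-alkoxydiene C5=C6(O3)–C7=C8 has its largest coefficient at C5 and the LUMO of the (Z)-enoate at C10, so a concerted but asynchronous transition state should form C5–C10 ahead of C8–C9. The closest known reaction type is the type 1 intramolecular Diels–Alder cyclisation of 2-alkoxy- or 2-silyloxy-1,3-dienes with enoates tethered by four atoms (here C4–C3–C2–C1) to give decalins. Ring A closes through C5–C10 as the arm on C3 bridges the 1,3-positions of the dihydrofuran, giving a chair inside a 2-oxabicyclo[3.2.1]octane, and ring B closes as the cis-fused [4+2] cyclohexene through C5–C10 plus C8–C9. C3 controls C10 and C5 because the arm can reach C5 only on its own face of the dihydrofuran and only with C1 endo, which puts O3 and C6 diaxial on ring A and the C10 methyl anti to O3; the Z geometry is transferred suprafacially so that the endo ester carbon C11 ends anti to the C10 methyl at C9, and the E-propenyl group sets C8, which is erased in step 13. The step needs facial, endo/exo and regiochemical control, all secured by the five-membered ring and the short tether rather than by a reagent, and it needs the dienophile geometry to survive the heating, which an ester should do. C5 is deliberately formed cis to the C10 methyl and is inverted in step 12.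

Step 9
Reactants: 15 methyl (3R,5S,8R,9R,10S)-3,6-epoxydrim-6-en-11-oate
Product: 16 (3R,5S,8S,9R,10R)-3,6-epoxydrim-6-en-11-ol
Conditions: LiAlH4, THF, 0 °C → rt; NaOH aq. work-up
Reagents that add atoms: none
Why: Hydride reduction of the hindered methyl ester should give the primary C11 alcohol without touching the base-stable bridged enol ether; no stereocentre is affected.

Step 10
Reactants: 16 (3R,5S,8S,9R,10R)-3,6-epoxydrim-6-en-11-ol; 17 isofraxidin (7-hydroxy-6,8-dimethoxy-2H-chromen-2-one)
Product: 18 7-{[(3R,5S,8S,9R,10R)-3,6-epoxydrim-6-en-11-yl]oxy}-6,8-dimethoxy-2H-chromen-2-one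
Conditions: PPh3, DIAD, THF, 0 → 50 °C
Reagents that add atoms: none
Why: Mitsunobu etherification: the acidic phenol should displace the oxyphosphonium of the primary C11 alcohol by SN2, while O3 is still masked in the enol ether so that no protecting group is needed; C9 is untouched.

Step 11
Reactants: 18 7-{[(3R,5S,8S,9R,10R)-3,6-epoxydrim-6-en-11-yl]oxy}-6,8-dimethoxy-2H-chromen-2-one
Product: 20 7-{[(3R,5S,8R,9R,10R)-3-hydroxy-6-oxodriman-11-yl]oxy}-6,8-dimethoxy-2H-chromen-2-one (cis-fused; in equilibrium with 19), via bridged hemiketal 19 (not isolated)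
Conditions: HCl (1 M aq.), THF, rt
Reagents that add atoms: water, O
Why: Acid-catalysed enol-ether hydrolysis: protonation at C7 gives the bridged oxocarbenium ion at C6, water adds, and the hemiketal opens to the C6 ketone and the free C3 hydroxyl; both tautomers, and any C5 epimer formed already, converge in step 12.

Step 12
Reactants: 20 7-{[(3R,5S,8R,9R,10R)-3-hydroxy-6-oxodriman-11-yl]oxy}-6,8-dimethoxy-2H-chromen-2-one
Product: 22 (3R,5R,8R,9R,10R)-11-[(6,8-dimethoxy-2-oxo-2H-chromen-7-yl)oxy]-6-oxodriman-3-yl 3-methylbutanoate (trans-fused), via cis-fused keto ester 21 (not isolated)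
Conditions: 3-methylbutanoyl chloride, DMAP, pyridine, CH2Cl2, 0 → 40 °C; then DBU, PhMe, 80 °C
Reagents that add atoms: 3-methylbutanoyl chloride, CC(C)CC(=O)Cl
Why: DMAP-catalysed acylation of the open form captures O3 as the isovalerate and shuts off the hemiketal, after which amidine-base enolisation should epimerise C5 (α to C6) under thermodynamic control to the trans fusion, since the cis isomer must place either C6 syn-diaxial to the C3 ester on ring A or the quaternary C4 axial on ring B.

Step 13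
Reactants: 22 (3R,5R,8R,9R,10R)-11-[(6,8-dimethoxy-2-oxo-2H-chromen-7-yl)oxy]-6-oxodriman-3-yl 3-methylbutanoate
Product: 23 (3R,5R,9R,10R)-11-[(6,8-dimethoxy-2-oxo-2H-chromen-7-yl)oxy]-6-oxodrim-7-en-3-yl 3-methylbutanoate (target, CNP0279705.1)
Conditions: IBX (2.5 equiv), DMSO–PhF (1:2), 70 °C
Reagents that add atoms: none
Why: IBX dehydrogenation of the ketone through its C6–C7 enol should introduce C7=C8, the only position that can be desaturated because C4 and C10 are quaternary; the C8 stereocentre disappears and C5 and C9 keep their configuration.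

Compound list
1 | methyl 3,3-dimethylpent-4-enoate | COC(=O)CC(C)(C)C=C | starting material
2 | methyl 3-methyl-3-(oxiran-2-yl)butanoate (racemic) | COC(=O)CC(C)(C)C1CO1 | intermediate
3 | methyl 3-methyl-3-[(2S)-oxiran-2-yl]butanoate | COC(=O)CC(C)(C)[C@H]1CO1 | intermediate
4 | 1-(trimethylsilyl)propyne | CC#C[Si](C)(C)C | starting material
5 | methyl (4R)-4-hydroxy-3,3-dimethyl-8-(trimethylsilyl)oct-7-ynoate | COC(=O)CC(C)(C)[C@H](O)CCC#C[Si](C)(C)C | intermediate
6 | (5R)-4,4-dimethyl-5-[4-(trimethylsilyl)but-3-yn-1-yl]oxolan-2-one | C[Si](C)(C)C#CCC[C@H]1OC(=O)CC1(C)C | intermediate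
7 | potassium (5R)-4,4-dimethyl-5-[4-(trimethylsilyl)but-3-yn-1-yl]-4,5-dihydrofuran-2-olate | C[Si](C)(C)C#CCC[C@H]1OC([O-])=CC1(C)C.[K+] | intermediate
8 | (5R)-4,4-dimethyl-5-[4-(trimethylsilyl)but-3-yn-1-yl]-4,5-dihydrofuran-2-yl diphenyl phosphate | C[Si](C)(C)C#CCC[C@H]1OC(OP(=O)(Oc2ccccc2)Oc2ccccc2)=CC1(C)C | intermediate
9 | (E)-prop-1-en-1-ylboronic acid | C/C=C/B(O)O | starting material
10 | (2R)-3,3-dimethyl-5-[(1E)-prop-1-en-1-yl]-2-[4-(trimethylsilyl)but-3-yn-1-yl]-2,3-dihydrofuran | C[Si](C)(C)C#CCC[C@H]1OC(/C=C/C)=CC1(C)C | intermediate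
11 | lithium 4-[(2R)-3,3-dimethyl-5-[(1E)-prop-1-en-1-yl]-2,3-dihydrofuran-2-yl]but-1-yn-1-ide | [Li]C#CCC[C@H]1OC(/C=C/C)=CC1(C)C | intermediate
12 | methyl 5-[(2R)-3,3-dimethyl-5-[(1E)-prop-1-en-1-yl]-2,3-dihydrofuran-2-yl]pent-2-ynoate | COC(=O)C#CCC[C@H]1OC(/C=C/C)=CC1(C)C | intermediate
13 | lithium methyl{(1E)-4-[(2R)-3,3-dimethyl-5-[(1E)-prop-1-en-1-yl]-2,3-dihydrofuran-2-yl]-1-(methoxycarbonyl)-2-methylbut-1-en-1-yl}cuprate (copper cis to the new methyl) | [Li+].C[Cu-]/C(C(=O)OC)=C(/CC[C@H]1OC(/C=C/C)=CC1(C)C)C | intermediate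
14 | methyl (2Z)-5-[(2R)-3,3-dimethyl-5-[(1E)-prop-1-en-1-yl]-2,3-dihydrofuran-2-yl]-3-methylpent-2-enoate | COC(=O)/C=C(C)\CC[C@H]1OC(/C=C/C)=CC1(C)C | intermediate
15 | methyl (3R,5S,8R,9R,10S)-3,6-epoxydrim-6-en-11-oate | COC(=O)[C@@H]1[C@H](C)C=C2O[C@@H]3CC[C@@]1(C)[C@H]2C3(C)C | intermediate
16 | (3R,5S,8S,9R,10R)-3,6-epoxydrim-6-en-11-ol | OC[C@@H]1[C@H](C)C=C2O[C@@H]3CC[C@@]1(C)[C@H]2C3(C)C | intermediate
17 | isofraxidin (7-hydroxy-6,8-dimethoxy-2H-chromen-2-one) | COc1cc2ccc(=O)oc2c(OC)c1O | starting material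
18 | 7-{[(3R,5S,8S,9R,10R)-3,6-epoxydrim-6-en-11-yl]oxy}-6,8-dimethoxy-2H-chromen-2-one | COc1cc2ccc(=O)oc2c(OC)c1OC[C@@H]1[C@H](C)C=C2O[C@@H]3CC[C@@]1(C)[C@H]2C3(C)C | intermediate
19 | 7-{[(3R,5S,6S,8R,9R,10R)-3,6-epoxy-6-hydroxydriman-11-yl]oxy}-6,8-dimethoxy-2H-chromen-2-one (bridged hemiketal) | COc1cc2ccc(=O)oc2c(OC)c1OC[C@@H]1[C@H](C)C[C@]2(O)O[C@@H]3CC[C@@]1(C)[C@H]2C3(C)C | intermediate
20 | 7-{[(3R,5S,8R,9R,10R)-3-hydroxy-6-oxodriman-11-yl]oxy}-6,8-dimethoxy-2H-chromen-2-one (cis-fused) | COc1cc2ccc(=O)oc2c(OC)c1OC[C@@H]1[C@H](C)CC(=O)[C@@H]2C(C)(C)[C@H](O)CC[C@]12C | intermediate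
21 | (3R,5S,8R,9R,10R)-11-[(6,8-dimethoxy-2-oxo-2H-chromen-7-yl)oxy]-6-oxodriman-3-yl 3-methylbutanoate (cis-fused) | COc1cc2ccc(=O)oc2c(OC)c1OC[C@@H]1[C@H](C)CC(=O)[C@@H]2C(C)(C)[C@H](OC(=O)CC(C)C)CC[C@]12C | intermediate
22 | (3R,5R,8R,9R,10R)-11-[(6,8-dimethoxy-2-oxo-2H-chromen-7-yl)oxy]-6-oxodriman-3-yl 3-methylbutanoate (trans-fused) | COc1cc2ccc(=O)oc2c(OC)c1OC[C@@H]1[C@H](C)CC(=O)[C@H]2C(C)(C)[C@H](OC(=O)CC(C)C)CC[C@]12C | intermediate
23 | (3R,5R,9R,10R)-11-[(6,8-dimethoxy-2-oxo-2H-chromen-7-yl)oxy]-6-oxodrim-7-en-3-yl 3-methylbutanoate | COc1cc2ccc(=O)oc2c(OC)c1OC[C@@H]1C(C)=CC(=O)[C@H]2C(C)(C)[C@H](OC(=O)CC(C)C)CC[C@]12C | target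

Total steps: 13. Longest linear sequence: 13 steps (fully linear from 1).

Steps most likely to fail

Step 8. The cycloaddition may be too slow for the congested C5–C10 bond (β,β-disubstituted enoate against a diene terminus next to the quaternary C4), so that the heat- and acid-sensitive dienyl ether decomposes before it cyclises. The fallback changes the dienophile activation and sets out from 14. DIBAL (CH2Cl2, −78 °C) should reduce the ester to (2Z)-5-[(2R)-3,3-dimethyl-5-[(1E)-prop-1-en-1-yl]-2,3-dihydrofuran-2-yl]-3-methylpent-2-en-1-ol F1. MnO2 (CH2Cl2, rt, used at once) should give the corresponding (2Z)-enal F2, a much stronger dienophile that is expected to cyclise in PhMe at or below 80 °C through the same tether-enforced geometry to (3R,5S,8R,9R,10S)-3,6-epoxydrim-6-en-11-al F3. NaBH4 (MeOH, 0 °C) then reduces F3 to 16, where the route is rejoined.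

Step 5. Hydrolysis or collapse of the five-membered ketene acetal phosphate may outrun oxidative addition and transmetalation. The fallback builds the diene by carbonyl addition and dehydration and sets out from 6. (E)-Prop-1-enyllithium (from (E)-1-bromopropene and t-BuLi, Et2O, −78 °C) should add once to the lactone to give the lactol (5R)-4,4-dimethyl-2-[(1E)-prop-1-en-1-yl]-5-[4-(trimethylsilyl)but-3-yn-1-yl]oxolan-2-ol F4. MsCl/Et3N (CH2Cl2, −20 °C → rt) should dehydrate F4 through the oxocarbenium ion to the conjugated endocyclic enol ether 10, where the route is rejoined.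

Step 12. Deprotonation at the congested C5–H may be too slow under amidine base, or the base may begin to open the coumarin lactone, leaving cis-fused material. The fallback moves the equilibration to the enone level and sets out from 21, isolated after the acylation stage. IBX (DMSO–PhF, 70 °C) should dehydrogenate it to (3R,5S,9R,10R)-11-[(6,8-dimethoxy-2-oxo-2H-chromen-7-yl)oxy]-6-oxodrim-7-en-3-yl 3-methylbutanoate F5. Camphorsulfonic acid (CHCl3, 50 °C) should then equilibrate C5 through the cross-conjugated dienol to the trans-fused 23, where the route ends.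

Further compounds
F1 | step 8 | (2Z)-5-[(2R)-3,3-dimethyl-5-[(1E)-prop-1-en-1-yl]-2,3-dihydrofuran-2-yl]-3-methylpent-2-en-1-ol | OC/C=C(C)\CC[C@H]1OC(/C=C/C)=CC1(C)C
F2 | step 8 | (2Z)-5-[(2R)-3,3-dimethyl-5-[(1E)-prop-1-en-1-yl]-2,3-dihydrofuran-2-yl]-3-methylpent-2-enal | O=C/C=C(C)\CC[C@H]1OC(/C=C/C)=CC1(C)C
F3 | step 8 | (3R,5S,8R,9R,10S)-3,6-epoxydrim-6-en-11-al | O=C[C@@H]1[C@H](C)C=C2O[C@@H]3CC[C@@]1(C)[C@H]2C3(C)C
F4 | step 5 | (5R)-4,4-dimethyl-2-[(1E)-prop-1-en-1-yl]-5-[4-(trimethylsilyl)but-3-yn-1-yl]oxolan-2-ol | C[Si](C)(C)C#CCC[C@H]1OC(O)(/C=C/C)CC1(C)C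
F5 | step 12 | (3R,5S,9R,10R)-11-[(6,8-dimethoxy-2-oxo-2H-chromen-7-yl)oxy]-6-oxodrim-7-en-3-yl 3-methylbutanoate | COc1cc2ccc(=O)oc2c(OC)c1OC[C@@H]1C(C)=CC(=O)[C@@H]2C(C)(C)[C@H](OC(=O)CC(C)C)CC[C@]12C
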